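In the midnight run target gains 58 percentage points in the 8.00 h after 12.0 h, against 2.4% in all the time before, so something holds the coupling back and then lets go.

- midnight: substrate 0.10 M; coupling partner 1.2 equiv; base 0.030 equiv; run made earlier
- flask: substrate 0.10 M; coupling partner 1.20 equiv; base 0.0200 equiv; time 4.0 d

midnight run (percent of the substrate charged)

| time / h | target / % | substrate / % |
|---|---|---|
| 1.50 | 0.6 | 99.1 |
| 4.00 | 0.1 | 97.2 |
| 8.00 | 0.3 | 97.9 |
| 12.0 | 2.4 | 97.0 |
| 20.0 | 60.3 | 38.2 |
| 25.0 | 80.5 | 12.1 |
| 30.0 | 82.1 | 2.9 |

(standard deviation of a reading: 1 percentage point)

- steps thought possible: substrate + coupling partner + released group -> target + 2 released group; substrate + coupling partner -> target + released group; base + released group <-> salt; target <-> isomer of the product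
- no earlier run changes the charge of base; that part of a forecast is a guess

- time, not beyond 4.0 d, at which the flask holds most target
- the amount of target, in percent of the substrate charged, at that time

What holds it back? I suppose that released group speeds the coupling and that base binds it at once and tightly, so while base stands, little released group is free and the slow uncatalysed route carries the reaction. The hold should then end when that route has released as much group as there was base. At 12.0 h the midnight readings show 3.00% of the substrate lost, beside a base charge of 0.030 equiv, so I read that time, within the scatter, as the end of the hold.

How long is the hold in this flask? I call it the base lag (the induction period) and scale it with the base charge, which gives 8.00 h for 0.0200 equiv. This is a guess, as no earlier run changes base.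

Where does the peak go? I expect the curve to move 4.00 h earlier. The midnight target readings level off between 25.0 h and 30.0 h, so I expect the flask's peak between 0.875 d and 1.08 d, about as high as the best midnight reading, 82.1%.

The forecast says 1 d and 83%, with the “whole curve then moves about 4 h earlier”. The flask gives 82.7% at 0.970 d.

    substrate + coupling partner + released group → target + 2 released group (k = 84.2 M⁻² h⁻¹)
    substrate + coupling partner → target + released group (k = 0.0210 M⁻¹ h⁻¹)
    base + released group ⇌ salt, settled at all times (K = 4.30 × 10⁶ M⁻¹)
    target ⇌ isomer of the product (K = 2.70, k = 0.0158 h⁻¹)

By 0.400 d this flask holds 0.00200 M of salt with 0.0264% of its base free, and the lag I reckoned for it, 0.333 d, is shorter than the 1.8 d half-life of target by the forward rate alone of its turning to isomer of the product, taken at 4.00 d. The slow route's pace in percent follows the substrate charge at fixed equivalents, so I reckon a lag of 0.833 d for the neighbour charged with 0.040 M of substrate, and at 4.00 d that neighbour holds 8.00 × 10⁻⁴ M of salt, 53.9% of target and still 9.51% of substrate.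

(All runs stem from a simulated flask with constants of no real substance.)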